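**Plan**

1. Labels (text only): ring A = O–C1(iPr)=C2–C3–C4–C5 (C4 is the spiro, bridging carbon); ring D = C4–C7–C8–C9–C10=C11–C18; ring B = C10–C11–C12–C13–C14; ring C = C11–C12–C15(C16O2H)–C17–C18; ring E = C18–C19–N(CH3)–C22–C7–C4.
2. Cuts: the pyran and the quaternary C4 go back to a bridging C4 ketone (C1–O ketal, C3=C2 olefination, C4–C5 formaldehyde aldol). C12–H/C15–H and C15–C16 go back through a dienoate and a dienyl triflate to an enone. The C10–C14 bond of ring B is cut by a retro vinylcyclopropane rearrangement to a cyclopropane spiro at C12. C7–C22 (Mannich), C11=C12 (aldol) and C18–C19/C18–C17 lead to cycloheptane-1,3-dione.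
3. Forward: ring D is bought; ring C by desymmetrising aldol condensation; ring E by Mannich bridging; the spirocyclopropane; ring B by its two-atom ring expansion; ring A last.
4. Enabling feature: ring B shares C11–C12 with ring C and C10=C11 with ring D, and C12 lies between C15 (a ketone before it becomes the CH–CO2H carbon) and C11, whose neighbour C10 is the γ-carbon of that enone. A cyclopropane spiro at C12 is therefore a 1-acyl-1-vinylcyclopropane (vinyl = C11=C10), and its rearrangement gives exactly the ring C12–C13–C14–C10–C11.
5. Stereochemistry: C18 from the catalytic enantioselective aldol desymmetrisation; C7 is forced by the bridge; C4 from face-selective hydroxymethylation; C12 and C15 together from one hydrogenation anti to the C5 methylene.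

Key step: step 7

Remark: the sense of induction of the amino-acid catalyst in step 4 is not known for this ring size; the enantiomer of phenylalanine is chosen so that it leads to 8.
Remark: centres that are erased in the next step (C10 of 12, C4 of 16), the anomeric C1 of 21 and 22, the E/Z geometry of 15 and the carbinol carbon of F1–F3 are left undefined in the SMILES.

**Route**

Step 1
Reactants: 1 cycloheptane-1,3-dione; 2 allyl acetate
Product: 3 2-(prop-2-en-1-yl)cycloheptane-1,3-dione
Conditions: Pd(PPh3)4 (2 mol %), DBU, PhMe, 60 °C
Reagents that add atoms: none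
Why: Tsuji–Trost C-allylation of the soft 1,3-dione enolate by the π-allyl palladium complex should give the 2-monoallyl dione (no stereocentre).

Step 2
Reactants: 3 2-(prop-2-en-1-yl)cycloheptane-1,3-dione; 4 1,3,5-trimethyl-1,3,5-triazinane
Product: 6 tert-butyl methyl{[2,7-dioxo-1-(prop-2-en-1-yl)cycloheptyl]methyl}carbamate, via Mannich base 5 (not isolated)
Conditions: 4 (0.4 equiv), AcOH, 40 °C; concentrate; then Boc2O, Et3N, CH2Cl2, rt
Reagents that add atoms: di-tert-butyl dicarbonate CC(C)(C)OC(=O)OC(=O)OC(C)(C)C
Why: Mannich reaction of the acidic tertiary C–H of the 2-substituted 1,3-dione with N-methylmethaniminium (released from the triazinane in acid) should build the quaternary carbon C18 carrying C19–N, and Boc capture of the secondary amine blocks retro-Mannich cleavage.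

Step 3
Reactants: 6 tert-butyl methyl{[2,7-dioxo-1-(prop-2-en-1-yl)cycloheptyl]methyl}carbamate
Product: 7 tert-butyl methyl{[2,7-dioxo-1-(2-oxopropyl)cycloheptyl]methyl}carbamate
Conditions: PdCl2 (10 mol %), CuCl, O2 (1 atm), DMF/H2O 7:1, rt
Reagents that add atoms: water O
Why: Tsuji–Wacker oxidation of the terminal alkene should give the methyl ketone (Markovnikov), the usual way to 2-acetonyl-1,3-diones.

Step 4
Reactants: 7 tert-butyl methyl{[2,7-dioxo-1-(2-oxopropyl)cycloheptyl]methyl}carbamate
Product: 8 (8aS)-bicyclic enedione (cyclopentenone C15(=O)–C12H=C11 fused to the cycloheptanone; C4 ketone; C18 quaternary)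
Conditions: phenylalanine (30 mol %) of the hand that gives 8, the matched enantiomer of CSA (15 mol %), DMF, 60 °C
Reagents that add atoms: none
Why: Amine-catalysed desymmetrising intramolecular aldol condensation of the Hajos–Parrish type, in which the enamine of the methyl ketone attacks one of the two enantiotopic ring carbonyls (5-enolexo) and water is lost, should set C18, the only stereocentre, under catalyst control.

Step 5
Reactants: 8 (8aS)-bicyclic enedione
Product: 10 tricyclic amino enedione, via amine salt 9 (not isolated)
Conditions: TFA/CH2Cl2 1:4, 0 °C to rt; evaporate; then 37% aq. HCHO (3 equiv), NaOAc/AcOH (pH ~5), EtOH, 60 °C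
Reagents that add atoms: formaldehyde C=O
Why: Boc cleavage and intramolecular Mannich reaction, in which the N-methyliminium is attacked by the enol of the C4 ketone at C7 (its only enolisable α-carbon; 6-endo closure, whereas closure at C17 would be 5-endo), should close the piperidine with C7 fixed by the bridge.

Step 6
Reactants: 10 tricyclic amino enedione
Product: 11 spiro-vinylcyclopropane (cyclopropane C13–C14 spiro at C12; alkene moved to C11=C10)
Conditions: diphenylvinylsulfonium triflate (1.1 equiv), t-BuOK (1.2 equiv), t-BuOH/THF, 0 °C to rt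
Reagents that add atoms: diphenylvinylsulfonium triflate C=C[S+](c1ccccc1)c1ccccc1.[O-]S(=O)(=O)C(F)(F)F
Why: Deconjugative α,α-dialkylation of the enone through its extended dienolate (α-attack at C12 on the vinylsulfonium, proton transfer, 3-exo-tet displacement of Ph2S) should give the spirocyclopropane, the C4 ketone being non-enolisable (C18 quaternary, C7 bridgehead).

Step 7
Reactants: 11 spiro-vinylcyclopropane
Product: 12 tetracyclic enone (ring B closed by the new C14–C10 bond; enone C15(=O)–C12=C11; C10–H)
Conditions: degassed 1,2-dichlorobenzene (0.02 M), 220 °C, sealed tube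
Reagents that add atoms: none
Why: Heating should homolyse a C12–CH2 bond of the spirocyclopropane to a 1,3-diradical whose C12 end is delocalised into the C11=C10 alkene and onto the C15 carbonyl, and the primary CH2 radical then recombines with the allyl terminus C10 (formal [1,3]-shift), so that the ring C12–C13–C14 grows by C11 and C10 into the cyclopentene while the double bond moves to C12=C11. The closest known reaction type is the thermal vinylcyclopropane–cyclopentene rearrangement of 1-acyl-1-vinylcyclopropanes and of spiro vinylcyclopropanes used for cyclopentene annulation. Ring B closes by radical recombination inside the tethered diradical, a five-membered closure that is not subject to the 5-endo restriction of the ionic alternative. The only new stereocentre, C10–H, is not controlled and need not be, because C10 becomes sp2 again in step 8. The step needs C–C recombination at C10 instead of O-closure to a dihydrofuran; O-closure is reversible and the conjugated enone is the thermodynamic sink, ring C holds the cyclopropane bonds about 60° out of the alkene plane with C10 within reach, and the two cyclopropane CH2 groups are equivalent so either cleavage gives 12. The bridging ketone and the tertiary amine have no low-energy thermal pathway.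

Step 8
Reactants: 12 tetracyclic enone
Product: 13 dienyl triflate (C15(OTf)=C12–C11=C10)
Conditions: KHMDS (0.95 equiv), THF, −78 to 0 °C; then PhNTf2, 0 °C
Reagents that add atoms: N-phenylbis(trifluoromethanesulfonimide) O=S(=O)(N(c1ccccc1)S(=O)(=O)C(F)(F)F)C(F)(F)F
Why: Equilibration with a slight deficit of base should give the extended dienolate by γ-deprotonation at C10 (both C10 epimers converge) and O-triflation then gives the linear dienyl triflate, as for steroidal 3,5-dienyl triflates.

Step 9
Reactants: 13 dienyl triflate
Product: 14 methyl dienoate (C15(CO2Me)=C12–C11=C10; C4 ketone)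
Conditions: Pd(OAc)2 (5 mol %), dppp (6 mol %), CO (1 atm), MeOH, Et3N, DMF, 60 °C
Reagents that add atoms: carbon monoxide [C-]#[O+]; methanol CO
Why: Palladium-catalysed alkoxycarbonylation of the alkenyl triflate (oxidative addition, CO insertion, methanolysis) should install C16 as the ester.

Step 10
Reactants: 14 methyl dienoate
Product: 16 bridging-carbon aldehyde (C4–H, C4–CHO), via enol ether 15 (not isolated)
Conditions: Ph3P(Cl)CH2OMe (3 equiv), KHMDS (2.8 equiv), THF, 0 to 50 °C; then 2 M aq. HCl/THF, rt; NaHCO3 work-up
Reagents that add atoms: (methoxymethyl)triphenylphosphonium chloride COC[P+](c1ccccc1)(c1ccccc1)c1ccccc1.[Cl-]; water O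
Why: Wittig methoxymethylenation of the hindered, non-enolisable bridging ketone and hydrolysis of the enol ether should homologate C4 by one carbon; the C4 configuration is irrelevant because C4 is enolised in step 11.

Step 11
Reactants: 16 bridging-carbon aldehyde
Product: 17 hydroxymethyl aldehyde (C4 quaternary; CHO over the piperidine, CH2OH = C5 over the C10=C11 bridge)
Conditions: 37% aq. HCHO (5 equiv), K2CO3 (0.5 equiv), MeOH/THF, rt to 40 °C
Reagents that add atoms: formaldehyde C=O
Why: Crossed aldol (hydroxymethylation) of the α-branched aldehyde with formaldehyde, in which the small electrophile should attack the exocyclic enolate at C4 from the side of the carbocyclic bridge (one axial C8–H and the flat sp2 C11) and not from the piperidine side (axial C19–H and C22–H), so that C5 ends over the C10=C11 bridge and the formyl carbon (future C3) over the piperidine.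

Step 12
Reactants: 17 hydroxymethyl aldehyde; 18 dimethyl (3-methyl-2-oxobutyl)phosphonate
Product: 19 E-enone (C4–C3H=C2H–C1(=O)–CH(CH3)2; C5–OH free)
Conditions: Ba(OH)2·8H2O (1.2 equiv), THF/H2O 40:1, rt
Reagents that add atoms: none
Why: Horner–Wadsworth–Emmons olefination of the neopentyl aldehyde under mild barium hydroxide conditions (to limit retro-aldol loss of formaldehyde) should give the E-enone that carries C2, C1 and the isopropyl group.

Step 13
Reactants: 19 E-enone
Product: 21 spirocyclic methyl ketal (2-methoxy-2-isopropyltetrahydropyran spiro at C4; dienoate intact), via hydroxy ketone 20 (not isolated)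
Conditions: H2 (1 atm), 10% Pd/C, CSA (1.2 equiv), MeOH, 3 Å MS, rt
Reagents that add atoms: methanol CO
Why: Hydrogenation of the disubstituted enone alkene (the tetrasubstituted dienoate reacts much more slowly) and acid-catalysed cyclisation of the δ-hydroxy ketone in methanol should give the cyclic mixed ketal, which also masks the C5 hydroxyl before step 14.

Step 14
Reactants: 21 spirocyclic methyl ketal
Product: 22 ketal ester (C12–H and C15–H cis, as in the target; C10=C11 kept)
Conditions: H2 (50 bar), [Ir(cod)(PCy3)(py)]BArF (10 mol %), CH2Cl2, rt (21 as its camphorsulfonate salt); NaHCO3 work-up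
Reagents that add atoms: none
Why: Iridium-catalysed hydrogenation of the tetrasubstituted α,β-alkene of the dienoate should add H2 cis to C12 and C15 from the face opposite the C5 methylene that sits over ring C, setting both centres in one event, while the C10=C11 alkene, buried next to the quaternary bridgehead C18, should stay.

Step 15
Reactants: 22 ketal ester
Product: 23 methyl ester of the target (enol ether C1=C2)
Conditions: TMSOTf (2.5 equiv), i-Pr2NEt (4 equiv), CH2Cl2, −20 to 0 °C
Reagents that add atoms: none
Why: Silyl-triflate-induced loss of methoxide to the cyclic oxocarbenium ion and deprotonation at the less hindered ring CH2 (C2) by the hindered base (ketal to enol ether elimination) should give the endocyclic enol ether; the low temperature avoids silylation of the ester.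

Step 16
Reactants: 23 methyl ester of the target
Product: 24 CNP0237695.1 (target acid)
Conditions: Me3SnOH (6 equiv), 1,2-dichloroethane, 80 °C; pH 6.5 phosphate buffer work-up
Reagents that add atoms: trimethyltin hydroxide C[Sn](C)(C)O
Why: Tin hydroxide-mediated cleavage of the methyl ester is near-neutral, so it should neither epimerise C15 (the ester sits on the more hindered face) nor hydrolyse the acid-labile enol ether.

**Compound list**

1 | cycloheptane-1,3-dione | O=C1CCCCC(=O)C1 | starting material
2 | allyl acetate (prop-2-en-1-yl acetate) | CC(=O)OCC=C | starting material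
3 | 2-(prop-2-en-1-yl)cycloheptane-1,3-dione | C=CCC1C(=O)CCCCC1=O | intermediate
4 | 1,3,5-trimethyl-1,3,5-triazinane | CN1CN(C)CN(C)C1 | starting material
5 | 2-[(methylamino)methyl]-2-(prop-2-en-1-yl)cycloheptane-1,3-dione (Mannich base, not isolated) | CNCC1(CC=C)C(=O)CCCCC1=O | intermediate
6 | tert-butyl methyl{[2,7-dioxo-1-(prop-2-en-1-yl)cycloheptyl]methyl}carbamate | C=CCC1(CN(C)C(=O)OC(C)(C)C)C(=O)CCCCC1=O | intermediate
7 | tert-butyl methyl{[2,7-dioxo-1-(2-oxopropyl)cycloheptyl]methyl}carbamate | CC(=O)CC1(CN(C)C(=O)OC(C)(C)C)C(=O)CCCCC1=O | intermediate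
8 | tert-butyl methyl{[(8aS)-2,8-dioxo-1,2,4,5,6,7,8,8a-octahydroazulen-8a-yl]methyl}carbamate (bicyclic enedione) | O=C1C=C2CCCCC(=O)[C@@]2(CN(C)C(=O)OC(C)(C)C)C1 | intermediate
9 | (8aS)-8a-[(methylamino)methyl]-4,5,6,7-tetrahydroazulene-2,8(1H,8aH)-dione (present as its trifluoroacetate, not isolated) | O=C1C=C2CCCCC(=O)[C@@]2(CNC)C1 | intermediate
10 | tricyclic amino enedione: 3-methyl-3-azabicyclo[4.3.1]decan-10-one (C4 = C10 ketone) fused along C18–C11 to the cyclopent-2-enone C15(=O)–C12H=C11; C7–H and C18 as in the target | O=C1C=C2CCC[C@@H]3CN(C)C[C@@]2(C1)C3=O | intermediate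
11 | spiro-vinylcyclopropane: 10 with a cyclopropane (C13, C14) spiro at C12 and the alkene at C11=C10 | O=C1C2(CC2)C2=CCC[C@@H]3CN(C)C[C@@]2(C1)C3=O | intermediate
12 | tetracyclic enone: ring B closed (C12–C13–C14–C10–C11), enone C15(=O)–C12=C11, C10–H (either epimer), bridging C4 ketone | O=C1C2=C3C(CC2)CC[C@@H]2CN(C)C[C@@]3(C1)C2=O | intermediate
13 | dienyl triflate: C15(OSO2CF3)=C12–C11=C10 | FC(F)(F)S(=O)(=O)OC1=C2CCC3=C2[C@@]4(C1)CN(C)C[C@@H](CC3)C4=O | intermediate
14 | methyl dienoate: C15(CO2CH3)=C12–C11=C10, bridging C4 ketone | COC(=O)C1=C2CCC3=C2[C@@]4(C1)CN(C)C[C@@H](CC3)C4=O | intermediate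
15 | methyl enol ether C4=CH–OCH3 (E/Z mixture, not isolated) | COC(=O)C1=C2CCC3=C2[C@@]4(C1)CN(C)C[C@@H](CC3)C4=COC | intermediate
16 | bridging-carbon aldehyde: C4–H, C4–CHO | COC(=O)C1=C2CCC3=C2[C@@]4(C1)CN(C)C[C@@H](CC3)C4C=O | intermediate
17 | hydroxymethyl aldehyde: quaternary C4 with CHO (future C3) over the piperidine and CH2OH (C5) over the C10=C11 bridge | COC(=O)C1=C2CCC3=C2[C@@]4(C1)CN(C)C[C@@H](CC3)[C@@]4(C=O)CO | intermediate
18 | dimethyl (3-methyl-2-oxobutyl)phosphonate | COP(=O)(CC(=O)C(C)C)OC | starting material
19 | E-enone: C4–C3H=C2H–C1(=O)–CH(CH3)2, C5–OH free | COC(=O)C1=C2CCC3=C2[C@@]4(C1)CN(C)C[C@@H](CC3)[C@@]4(/C=C/C(=O)C(C)C)CO | intermediate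
20 | hydroxy ketone: C4–CH2CH2–C(=O)–CH(CH3)2, C5–OH (not isolated) | COC(=O)C1=C2CCC3=C2[C@@]4(C1)CN(C)C[C@@H](CC3)[C@@]4(CCC(=O)C(C)C)CO | intermediate
21 | spirocyclic methyl ketal: 2-methoxy-2-isopropyltetrahydropyran spiro at C4, dienoate intact | CC(C)C1(OC)CC[C@@]2(CO1)[C@@H]1CCC3=C4C(CC3)=C(C(=O)OC)C[C@@]42CN(C)C1 | intermediate
22 | ketal ester: as 21 but C12–H and C15–H cis (target configuration), C10=C11 kept | CC(C)C1(OC)CC[C@@]2(CO1)[C@@H]1CCC3=C4[C@H](CC3)[C@H](C(=O)OC)C[C@@]42CN(C)C1 | intermediate
23 | methyl ester of the target (6-isopropyl-3,4-dihydro-2H-pyran formed) | CC(C)C1=CC[C@@]2(CO1)[C@@H]1CCC3=C4[C@H](CC3)[C@H](C(=O)OC)C[C@@]42CN(C)C1 | intermediate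
24 | CNP0237695.1 | CC(C)C1=CC[C@@]2(CO1)[C@@H]1CCC3=C4[C@H](CC3)[C@H](C(=O)O)C[C@@]42CN(C)C1 | target

**Count and risks**

Total steps: 16. Longest linear sequence: 16 steps (from 1).

Step 14. The hydrogenation may add hydrogen 1,4 across the diene or reduce or shift the C10=C11 alkene. The iridium may also be steered to the wrong face by the ring oxygen, or be poisoned by the amine. Fallback: from 21, a ligand-accelerated copper hydride 1,4-reduction (Cu(OAc)2, 1,2-bis(diphenylphosphino)benzene, diethoxymethylsilane, PhMe) delivers hydride to C12 from the open face. By analogy with dienones that bear a hindered tetrasubstituted γ,δ-alkene, that alkene should not be engaged. The product is the silyl ketene acetal F5, and its kinetic protonation at C15 (2,6-di-tert-butylphenol, then aqueous fluoride), again from the face away from C5, returns to the route at 22.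

Step 11. Formaldehyde may attack the other face of the exocyclic enolate (C5 then ends over the piperidine). Retro-aldol loss of formaldehyde and crossed Cannizzaro reduction are also possible. Fallback: the order of the two C–C bond formations at C4 is reversed. From 16, base-catalysed Michael addition (DBU, MeCN) to 4-methylpent-1-en-3-one brings in the three-carbon chain from the face that formaldehyde preferred and gives the keto aldehyde F4. Chemoselective reduction of its aldehyde (NaBH4, MeOH, −40 °C) gives 20, and ketalisation under the acid/methanol conditions of step 13 rejoins the route at 21.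

Step 4. The catalyst may discriminate poorly between the two enantiotopic ring carbonyls, or the five-ring enamine aldolisation may be slow and allow retro-Claisen opening of the 2,2-disubstituted dione. Fallback: the desymmetrisation is moved to a reduction. From 6, Ru(II)–TsDPEN transfer hydrogenation (HCO2H/Et3N) reduces one of the two enantiotopic ketones to the hydroxy ketone F1. Wacker oxidation as in step 3 gives the hydroxy diketone F2. Achiral enamine aldol condensation (pyrrolidine, AcOH) gives the hydroxy enone F3, and Dess–Martin oxidation of the carbinol returns to the route at 8.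

**Further compounds**

F1 | step 4 | tert-butyl {[(1S)-2-hydroxy-7-oxo-1-(prop-2-en-1-yl)cycloheptyl]methyl}methylcarbamate (carbinol configuration immaterial) | C=CC[C@]1(CN(C)C(=O)OC(C)(C)C)C(O)CCCCC1=O
F2 | step 4 | tert-butyl {[2-hydroxy-7-oxo-1-(2-oxopropyl)cycloheptyl]methyl}methylcarbamate (C18 as in 8) | CC(=O)C[C@]1(CN(C)C(=O)OC(C)(C)C)C(O)CCCCC1=O
F3 | step 4 | tert-butyl {[(8aS)-8-hydroxy-2-oxo-1,2,4,5,6,7,8,8a-octahydroazulen-8a-yl]methyl}methylcarbamate | O=C1C=C2CCCCC(O)[C@@]2(CN(C)C(=O)OC(C)(C)C)C1
F4 | step 11 | keto aldehyde: quaternary C4 with CH2CH2C(=O)CH(CH3)2 over the piperidine and CHO (C5) over the C10=C11 bridge | COC(=O)C1=C2CCC3=C2[C@@]4(C1)CN(C)C[C@@H](CC3)[C@]4(C=O)CCC(=O)C(C)C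
F5 | step 14 | silyl ketene acetal of 22 (C12–H set; C15=C(OCH3)OSi(CH3)(OEt)2) | CC(C)C1(OC)CC[C@@]2(CO1)[C@@H]1CCC3=C4[C@H](CC3)C(=C(OC)O[Si](C)(OCC)OCC)C[C@@]42CN(C)C1
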